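## Structural features

- The target is a 4H-chromen-4-one whose carbocycle (C5 to C8) is fully saturated and carries four contiguous secondary hydroxyls. C2 of the γ-pyranone ring carries a two-carbon tether to a 3-hydroxy-4-methoxyphenyl ring.
- The configuration is (5S,6S,7R,8S): O5/O6 cis, O6/O7 trans, O7/O8 trans, so O5 and O8 are cis across the ring.
- C5 and C8 are both allylic to the tetrasubstituted C4a=C8a bond of the vinylogous ester. The C5 hydroxyl lies peri to the C4 carbonyl and can hydrogen-bond to it. C8–H is the γ-hydrogen of the vinylogous ester and is acidic.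
- Any intermediate with leaving groups at C5 or C8 and unsaturation in the carbocycle is one or two eliminations from an aromatic chromone, so acid, base and heat must stay mild. Amines are avoided because they can turn 4-pyranones into 4-pyridones.
- The real difficulty is twofold. Four stereocentres must be set on a ring fused to a flat, achiral heterocycle with no resident stereocentre. The two halves C5/C6 and C8/C7 are constitutionally almost alike yet need opposite relative configurations (cis and trans).
- The key step exploits the C4a=C8a double bond flanked by the cis oxygens at C5 and C8. This is the imprint of an (E,E)-1,4-dioxygenated butadiene added across that bond, the double bond being restored by loss of a sulfinyl group from C4a that also serves as the chiral controller.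

## Logic of the disconnections

**22 back to 19.** Only oxygen–protecting-group bonds are cut: the phenolic benzyl ether, the 5,6-carbonate and the O8 silyl ether. The skeleton does not simplify, but the order matters. The silyl group goes first under buffered fluoride (no silyl migration), the carbonate second under catalytic base (nothing on the ring can then leave easily), the benzyl group last under neutral hydrogenolysis. The forward steps must be three orthogonal, mild removals.

**19 back to 17 through 18.** The C6–O and C7–O bonds are cut. The cis-5,6/trans-6,7 pattern is an anti addition of two oxygens across C6=C7 in which the C6 oxygen is delivered from O5. This removes two stereocentres and leaves a cis-5,8-dioxygenated cyclohexadiene. The forward steps need epoxidation anti to both allylic substituents and opening at C6 by the O5 carbonate only, so O8 must carry a group that cannot participate.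

**17 back to 14 through 16 and 15.** Oxygen–acyl and oxygen–silyl bonds are cut. The two acetates of 14 play the same role and must be told apart before O5 can act as the internal nucleophile. The gain is a return to the direct cycloadduct. The forward steps need deacetylation without aromatisation and a site-selective reaction at O8, which relies on the hydrogen bond and peri shielding at O5.

**14 back to 11 and 12.** C4a–C5 and C8–C8a are cut. A C4a=C8a bond flanked by cis oxygens is the retron of a [4+2] addition followed by elimination. The carbocycle and both stereocentres disappear, leaving a monocyclic pyranone and a four-carbon diene. The sulfinyl group on C4a must activate the dienophile, select its face and then leave; endo and facial selectivity are both required. As a check of the stereochemical bookkeeping, the adduct is (5R,8S) and the target is (5S,8S) at the same two carbons with unchanged geometry; only the CIP ranking at C5 changes once C6 carries oxygen.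

**11 back to 9 and 6 through 10.** In chromone numbering, C2–C3 and O1–C8a are cut. A design correction is built in here. Formylating a free β,δ-diketo sulfoxide with a formamide acetal would attack the methylene between the two carbonyls, not the sulfinyl-bearing carbon, and a β-keto ester would quench a lithiated sulfoxide by proton transfer. In 9 the aminomethylene carbon is therefore already in place and the acetyl methyl is the only enolisable site. The gain is convergence into a sulfur fragment and an aryl fragment. The forward step needs C-acylation of the enolate with the sulfoxide intact and an acid-induced ring closure.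

**9 back to 8 and 7.** C4a–C8a (the aminomethylene carbon) and C4–C4a (acetyl to sulfinyl carbon) are cut. Both are standard reactions of the α-sulfinyl carbanion and of the active methylene, and the chirality at sulfur is bought in 7. Sulfur must not racemise.

**6 back to 5, then 1 and 2.** The bond between the benzylic carbon and the carbon α to the carboxyl is cut. An aldehyde plus a malonate equivalent gives the chain; the reductive variant avoids a catalytic hydrogenation that would remove the benzyl ether.

## Other disconnections considered

**Alternative 1:** The carbocycle is cut at C4a–C5 and the whole pyranone is added later. D-glucose A1 is taken to the 5-enopyranoside A2. In the forward key step, catalytic Hg(OCOCF3)2 in aqueous acetone hydrates the exocyclic enol ether, the ring opens to a keto aldehyde, and an intramolecular aldol closes the cyclohexanone A3.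
- In its favour: C6, C7 and C8 come from the sugar with no selectivity question, and C5 comes from a chair-like aldol that places the new hydroxyl cis to the neighbouring benzyloxy group. A3 maps exactly onto C5 to C8 of 22. On stereochemical security this is better than the chosen plan. Uniform benzyl protection allows one final hydrogenolysis, which is also better than the three-stage endgame used here.
- Against it: the pyranone must be grown on a β-hydroxy ketone. Acylation at C4a and cyclodehydration through the C8a enol put C5–O β to one or two carbonyls in every intermediate, so elimination and then aromatisation threaten throughout. Enolisation must also choose C4a over C8, and a mercury salt is needed.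
- Comparison: the step count is about equal. The chosen plan is better on convergence and because the heterocycle exists before any oxygenated sp3 carbon is made.

**Alternative 2:** The cut is C7–C8. The precursor is the pyranone aldehyde A4, with a benzyloxymethyl group on C8a and a chiral dialkoxy aldehyde chain on C4a. In the forward key step, t-BuMe2SiOSO2CF3 and triethylamine silylate the C4 oxygen and remove a C8 proton, and the resulting 2-alkylidene-2H-pyran adds to the C7 aldehyde to give A5.
- In its favour: the γ-nucleophilicity of 2-alkyl-4-pyranones is inherent, the closure is intramolecular and cold, and the trans,trans arrangement of O6/O7/O8 is what an all-equatorial chair-like closure should prefer. No auxiliary and no high-pressure equipment are needed, which is operationally better than the chosen key step. A5 already carries all four oxygens and needs only one hydrogenolysis, so it is better on economy after the key step.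
- Against it: A4 is a fully substituted pyranone with two stereocentres, requiring a long chiral-pool sequence and a C–C bond to the pyranone 3-position. Its α-alkoxy aldehyde can epimerise or eliminate under the amine. Two stereocentres are set under substrate control only, and in A5 the C7 oxygen is β to the acidic C8–H.
- Comparison: the chosen plan makes two C–C bonds and the ring from simple partners; the alternative makes one C–C bond from an elaborate precursor and is probably longer overall.

**Alternative 3:** The cut is C5–O and C6–O. The flat parent chromone A6 would be dihydroxylated by an engineered toluene- or naphthalene-dioxygenase-type non-heme iron enzyme, which delivers both atoms of O2 to one face of C5–C6 to give the cis-dihydrodiol A7.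
- In its favour: A6 is achiral and a few steps from commodity materials, no protecting groups are needed, and the cis-5,6-diol, which costs steps 7 to 11 in the chosen plan, arrives in one operation. If a fitting enzyme exists, step economy is clearly better and enantiocontrol is equal or better.
- Against it: no enzyme can be assumed to accept an electron-poor, 2-substituted chromone with a competing electron-rich arene in the side chain. Regioselectivity (5,6 against 7,8 against the side-chain ring) and the absolute sense are dictated by the protein. A7 is an arene hydrate that dehydrates readily to a phenol, and the trans-7,8-diol still needs a face- and regio-controlled anti-dioxygenation.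
- Comparison: the chosen plan is longer but rests on reagent and auxiliary control that can be reasoned out beforehand; the alternative rests on enzyme screening.

Key step: step 6

Remark: 1 is taken as the commercially available benzyl ether of isovanillin (one O-benzylation away if it must be made).

Remark: the geometry of the aminomethylene double bond in 9 and 10 is left unassigned because it is lost on ring closure. The descriptor changes at sulfur (S in 7 and 8, R from 9 on) and at C5 (R in 13 to 17, S from 18 on) reflect CIP ranking only, not inversion.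

## Steps

Step 1
Reactants: 1 3-benzyloxy-4-methoxybenzaldehyde; 2 Meldrum's acid (2,2-dimethyl-1,3-dioxane-4,6-dione)
Product: 5 3-(3-benzyloxy-4-methoxyphenyl)propanoic acid, via arylidene Meldrum's acid 3 (not isolated), via arylmethyl Meldrum's acid 4 (not isolated)
Conditions: HCO2H/Et3N (5:2), 95–100 °C; then aq. HCl
Reagents that add atoms: none
Why: Knoevenagel condensation, conjugate reduction of the arylidene by formate (hydride transfer) and hydrolysis–decarboxylation of the alkylated Meldrum's acid run in one pot; no hydrogenation catalyst is present, so the benzyl ether should survive.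

Step 2
Reactants: 5 3-(3-benzyloxy-4-methoxyphenyl)propanoic acid
Product: 6 3-(3-benzyloxy-4-methoxyphenyl)propanoyl chloride
Conditions: (COCl)2, DMF (cat.), CH2Cl2, 0 °C → rt
Reagents that add atoms: oxalyl chloride, ClC(=O)C(Cl)=O
Why: Vilsmeier-type activation converts the acid into the acyl chloride under cold, neutral conditions that spare the benzyl ether; the crude chloride is used directly.

Step 3
Reactants: 7 (S)-methyl p-tolyl sulfoxide
Product: 8 (S)-1-(p-tolylsulfinyl)propan-2-one
Conditions: LiN(i-Pr)2 (2.1 equiv), THF, −78 °C; EtOAc, −78 → −20 °C; aq. NH4Cl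
Reagents that add atoms: ethyl acetate, CCOC(C)=O
Why: α-Lithiation of the methyl sulfoxide and Claisen-type C-acylation by the ester; the second equivalent of base takes up the more acidic β-keto sulfoxide as it forms, and sulfur is not touched.

Step 4
Reactants: 8 (S)-1-(p-tolylsulfinyl)propan-2-one
Product: 9 (R)-4-(dimethylamino)-3-(p-tolylsulfinyl)but-3-en-2-one
Conditions: Me2NCH(OMe)2 (1.2 equiv), toluene, rt → 40 °C
Reagents that add atoms: N,N-dimethylformamide dimethyl acetal, COC(OC)N(C)C
Why: The only active methylene (between C=O and S=O) condenses with the formamide acetal to a push–pull enaminone, which places the future C8a before a second carbonyl exists, so there is no regiochemical ambiguity.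

Step 5
Reactants: 9 (R)-4-(dimethylamino)-3-(p-tolylsulfinyl)but-3-en-2-one; 6 3-(3-benzyloxy-4-methoxyphenyl)propanoyl chloride
Product: 11 (R)-2-[2-(3-benzyloxy-4-methoxyphenyl)ethyl]-5-(p-tolylsulfinyl)-4H-pyran-4-one, via diketone enaminone 10 (not isolated)
Conditions: LiN(SiMe3)2 (2.2 equiv), THF, −78 °C; 6, −78 °C; then CF3CO2H, CH2Cl2, 0 °C → rt
Reagents that add atoms: none
Why: The acetyl methyl is the only enolisable site of 9; its lithium enolate is C-acylated by 6 (the second equivalent of base absorbs the diketone proton), and acid then triggers 6-endo addition of the enol oxygen to the aminomethylene carbon with loss of dimethylamine. This is the established γ-pyranone synthesis from enolates of β-amino or β-alkoxy enones and acyl chlorides, applied to a sulfinyl-bearing enaminone.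

Step 6
Reactants: 11 (R)-2-[2-(3-benzyloxy-4-methoxyphenyl)ethyl]-5-(p-tolylsulfinyl)-4H-pyran-4-one; 12 (1E,3E)-1,4-diacetoxybuta-1,3-diene
Product: 14 (5R,8S)-5,8-diacetoxy-2-[2-(3-benzyloxy-4-methoxyphenyl)ethyl]-5,8-dihydro-4H-chromen-4-one, via endo cycloadduct 13 (not isolated)
Conditions: 12 (3 equiv), CH2Cl2, 12 kbar, 35 °C; then 1 bar, 45 °C
Reagents that add atoms: none
Why: A normal-demand Diels–Alder reaction between the HOMO of 12 and the C4a=C8a bond of 11, whose LUMO is lowered by both the C4 carbonyl and the sulfinyl group, forms C4a–C5 and C8–C8a in one concerted, suprafacial [4+2] event and so closes the carbocycle as cycloadduct 13. The closest known reaction type is the cycloaddition of enantiopure 2-(p-tolylsulfinyl)quinones and 2-sulfinyl enones with loss of the sulfoxide in the same pot, together with cycloadditions at the C2=C3 bond of 3-acyl chromones. In 13 the sulfinyl group on C4a and the hydrogen on C8a are syn and nearly eclipsed because they were cis on the dienophile, so thermal syn-elimination of p-toluenesulfenic acid on gentle warming should restore the C4a=C8a bond, remove the auxiliary and erase the two transient ring-fusion stereocentres. The cis relation of C5 and C8 follows from the E,E geometry of 12 and suprafacial addition. The absolute configuration is set by the sulfur stereocentre: in the dipole-minimised s-cis conformer (S–O syn-coplanar with C4a=C8a) the p-tolyl group covers one face, the diene adds to the lone-pair face endo to the pyranone carbonyl, and both acetoxy groups end on the face from which the diene came, which is (5R,8S). Both facial and endo selectivity are needed because a wrong-face or an exo event gives the enantiomer after elimination; site selectivity for C4a=C8a over the other ring double bond follows from the missing sulfinyl activation there. Elimination toward C8a–H and not toward C5–H (also syn to sulfur but gauche) is favoured by alignment and by regaining the pyranone. High pressure is chosen because both diene termini are substituted and one bonds to a fully substituted carbon; pressure accelerates the cycloaddition at a temperature where loss of acetic acid from 14 is slow.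

Step 7
Reactants: 14 (5R,8S)-5,8-diacetoxy-2-[2-(3-benzyloxy-4-methoxyphenyl)ethyl]-5,8-dihydro-4H-chromen-4-one
Product: 15 (5R,8S)-2-[2-(3-benzyloxy-4-methoxyphenyl)ethyl]-5,8-dihydroxy-5,8-dihydro-4H-chromen-4-one
Conditions: K2CO3 (0.2 equiv), MeOH, 0 °C
Reagents that add atoms: none
Why: Zemplén-type transesterification removes both allylic acetates; a weak base in substoichiometric amount at 0 °C is used because deprotonation at C8 followed by 1,4-loss of the C5 acetate would aromatise the ring, and amines are avoided because they can convert 4-pyranones into 4-pyridones.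

Step 8
Reactants: 15 (5R,8S)-2-[2-(3-benzyloxy-4-methoxyphenyl)ethyl]-5,8-dihydroxy-5,8-dihydro-4H-chromen-4-one
Product: 16 (5R,8S)-2-[2-(3-benzyloxy-4-methoxyphenyl)ethyl]-8-(tert-butyldimethylsilyloxy)-5-hydroxy-5,8-dihydro-4H-chromen-4-one
Conditions: t-BuMe2SiCl (1.1 equiv), imidazole, DMF, −20 → 0 °C
Reagents that add atoms: tert-butyldimethylsilyl chloride, CC(C)(C)[Si](C)(C)Cl
Why: Kinetic monosilylation: the C5 hydroxyl is hydrogen-bonded to and flanked by the peri C4 carbonyl while the C8 hydroxyl is free, so a bulky silyl chloride in limiting amount should go to O8.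

Step 9
Reactants: 16 (5R,8S)-2-[2-(3-benzyloxy-4-methoxyphenyl)ethyl]-8-(tert-butyldimethylsilyloxy)-5-hydroxy-5,8-dihydro-4H-chromen-4-one
Product: 17 (5R,8S)-2-[2-(3-benzyloxy-4-methoxyphenyl)ethyl]-5-(tert-butoxycarbonyloxy)-8-(tert-butyldimethylsilyloxy)-5,8-dihydro-4H-chromen-4-one
Conditions: (t-BuOCO)2O, DMAP (0.2 equiv), MeCN, 0 °C → rt
Reagents that add atoms: di-tert-butyl dicarbonate, CC(C)(C)OC(=O)OC(=O)OC(C)(C)C
Why: DMAP-catalysed acylation of the remaining hindered secondary alcohol; the carbonate is put on O5 because only a nucleophile on that oxygen can later deliver oxygen to C6 cis to C5–O.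

Step 10
Reactants: 17 (5R,8S)-2-[2-(3-benzyloxy-4-methoxyphenyl)ethyl]-5-(tert-butoxycarbonyloxy)-8-(tert-butyldimethylsilyloxy)-5,8-dihydro-4H-chromen-4-one
Product: 18 (5S,6R,7R,8S)-2-[2-(3-benzyloxy-4-methoxyphenyl)ethyl]-5-(tert-butoxycarbonyloxy)-8-(tert-butyldimethylsilyloxy)-6,7-epoxy-5,6,7,8-tetrahydro-4H-chromen-4-one (epoxide oxygen trans to O5 and O8)
Conditions: mCPBA, CH2Cl2, 0 °C → rt
Reagents that add atoms: 3-chloroperoxybenzoic acid, OOC(=O)c1cccc(Cl)c1
Why: Prilezhaev epoxidation; the pyranone double bonds are electron-poor and should be inert to the peracid, and with both allylic oxygens capped (no hydrogen-bond direction) the reagent should approach C6=C7 from the face opposite the two cis substituents, which sets C6 and C7. Any carbonate closure caused early by the liberated carboxylic acid only anticipates step 11.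

Step 11
Reactants: 18 (5S,6R,7R,8S)-2-[2-(3-benzyloxy-4-methoxyphenyl)ethyl]-5-(tert-butoxycarbonyloxy)-8-(tert-butyldimethylsilyloxy)-6,7-epoxy-5,6,7,8-tetrahydro-4H-chromen-4-one
Product: 19 (5S,6R,7R,8S)-2-[2-(3-benzyloxy-4-methoxyphenyl)ethyl]-8-(tert-butyldimethylsilyloxy)-7-hydroxy-5,6,7,8-tetrahydro-4H-chromen-4-one 5,6-cyclic carbonate (cis-fused)
Conditions: BF3·OEt2 (0.3 equiv), CH2Cl2, −40 → −10 °C
Reagents that add atoms: none
Why: Lewis-acid activation of the epoxide lets the carbonyl oxygen of the neighbouring tert-butyl carbonate attack C6 from the rear (5-exo-tet, inversion), and the resulting 2-tert-butoxy-1,3-dioxolan-2-ylium ion loses isobutene to give the cis-fused carbonate; C6–O therefore ends cis to C5–O while C7 keeps its epoxide oxygen trans to both neighbours. The proton set free regenerates the acid, so a substoichiometric amount should suffice, and the O8 silyl ether cannot participate.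

Step 12
Reactants: 19 (5S,6R,7R,8S)-2-[2-(3-benzyloxy-4-methoxyphenyl)ethyl]-8-(tert-butyldimethylsilyloxy)-7-hydroxy-5,6,7,8-tetrahydro-4H-chromen-4-one 5,6-cyclic carbonate
Product: 20 (5S,6R,7S,8S)-2-[2-(3-benzyloxy-4-methoxyphenyl)ethyl]-7,8-dihydroxy-5,6,7,8-tetrahydro-4H-chromen-4-one 5,6-cyclic carbonate
Conditions: HF·pyridine, pyridine/THF, 0 °C → rt
Reagents that add atoms: none
Why: Fluoride-driven Si–O cleavage under buffered, weakly acidic conditions; carbonate, benzyl ether and pyranone should be inert, and the silyl migration that base could cause is avoided.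

Step 13
Reactants: 20 (5S,6R,7S,8S)-2-[2-(3-benzyloxy-4-methoxyphenyl)ethyl]-7,8-dihydroxy-5,6,7,8-tetrahydro-4H-chromen-4-one 5,6-cyclic carbonate
Product: 21 (5S,6S,7R,8S)-2-[2-(3-benzyloxy-4-methoxyphenyl)ethyl]-5,6,7,8-tetrahydroxy-5,6,7,8-tetrahydro-4H-chromen-4-one
Conditions: K2CO3 (0.2 equiv), MeOH, 0 °C
Reagents that add atoms: none
Why: Base-catalysed methanolysis of the five-membered carbonate to the cis-diol and dimethyl carbonate; with only hydroxyl groups (poor leaving groups) left on the ring, brief exposure to catalytic carbonate at 0 °C should not trigger elimination.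

Step 14
Reactants: 21 (5S,6S,7R,8S)-2-[2-(3-benzyloxy-4-methoxyphenyl)ethyl]-5,6,7,8-tetrahydroxy-5,6,7,8-tetrahydro-4H-chromen-4-one
Product: 22 (5S,6S,7R,8S)-5,6,7,8-tetrahydroxy-2-[2-(3-hydroxy-4-methoxyphenyl)ethyl]-5,6,7,8-tetrahydro-4H-chromen-4-one
Conditions: H2 (1 atm), Pd/C (10 wt%), EtOAc/MeOH, rt
Reagents that add atoms: none
Why: Hydrogenolysis of the aryl benzyl ether over palladium on carbon; this cleavage is much faster than reduction of the vinylogous-ester double bonds of the pyranone, no other reducible group remains, and the product needs only filtration.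

## Compound list

1 | 3-benzyloxy-4-methoxybenzaldehyde | COc1ccc(C=O)cc1OCc1ccccc1 | starting material
2 | Meldrum's acid | CC1(C)OC(=O)CC(=O)O1 | starting material
3 | 5-[(3-benzyloxy-4-methoxyphenyl)methylidene]-2,2-dimethyl-1,3-dioxane-4,6-dione | COc1ccc(C=C2C(=O)OC(C)(C)OC2=O)cc1OCc1ccccc1 | intermediate (not isolated)
4 | 5-[(3-benzyloxy-4-methoxyphenyl)methyl]-2,2-dimethyl-1,3-dioxane-4,6-dione | COc1ccc(CC2C(=O)OC(C)(C)OC2=O)cc1OCc1ccccc1 | intermediate (not isolated)
5 | 3-(3-benzyloxy-4-methoxyphenyl)propanoic acid | COc1ccc(CCC(=O)O)cc1OCc1ccccc1 | intermediate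
6 | 3-(3-benzyloxy-4-methoxyphenyl)propanoyl chloride | COc1ccc(CCC(Cl)=O)cc1OCc1ccccc1 | intermediate
7 | (S)-methyl p-tolyl sulfoxide | C[S@](=O)c1ccc(C)cc1 | starting material
8 | (S)-1-(p-tolylsulfinyl)propan-2-one | CC(=O)C[S@](=O)c1ccc(C)cc1 | intermediate
9 | (R)-4-(dimethylamino)-3-(p-tolylsulfinyl)but-3-en-2-one | CC(=O)C(=CN(C)C)[S@](=O)c1ccc(C)cc1 | intermediate
10 | (R)-1-(3-benzyloxy-4-methoxyphenyl)-7-(dimethylamino)-6-(p-tolylsulfinyl)hept-6-ene-3,5-dione | COc1ccc(CCC(=O)CC(=O)C(=CN(C)C)[S@](=O)c2ccc(C)cc2)cc1OCc1ccccc1 | intermediate (not isolated)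
11 | (R)-2-[2-(3-benzyloxy-4-methoxyphenyl)ethyl]-5-(p-tolylsulfinyl)-4H-pyran-4-one | COc1ccc(CCc2cc(=O)c(co2)[S@](=O)c2ccc(C)cc2)cc1OCc1ccccc1 | intermediate
12 | (1E,3E)-1,4-diacetoxybuta-1,3-diene | CC(=O)O/C=C/C=C/OC(C)=O | starting material
13 | (4aS,5R,8S,8aS)-5,8-diacetoxy-2-[2-(3-benzyloxy-4-methoxyphenyl)ethyl]-4a-[(R)-p-tolylsulfinyl]-4a,5,8,8a-tetrahydro-4H-chromen-4-one | COc1ccc(CCC2=CC(=O)[C@]3([S@](=O)c4ccc(C)cc4)[C@H](OC(C)=O)C=C[C@H](OC(C)=O)[C@@H]3O2)cc1OCc1ccccc1 | intermediate (not isolated)
14 | (5R,8S)-5,8-diacetoxy-2-[2-(3-benzyloxy-4-methoxyphenyl)ethyl]-5,8-dihydro-4H-chromen-4-one | COc1ccc(CCc2cc(=O)c3c(o2)[C@@H](OC(C)=O)C=C[C@H]3OC(C)=O)cc1OCc1ccccc1 | intermediate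
15 | (5R,8S)-2-[2-(3-benzyloxy-4-methoxyphenyl)ethyl]-5,8-dihydroxy-5,8-dihydro-4H-chromen-4-one | COc1ccc(CCc2cc(=O)c3c(o2)[C@@H](O)C=C[C@H]3O)cc1OCc1ccccc1 | intermediate
16 | (5R,8S)-2-[2-(3-benzyloxy-4-methoxyphenyl)ethyl]-8-(tert-butyldimethylsilyloxy)-5-hydroxy-5,8-dihydro-4H-chromen-4-one | COc1ccc(CCc2cc(=O)c3c(o2)[C@@H](O[Si](C)(C)C(C)(C)C)C=C[C@H]3O)cc1OCc1ccccc1 | intermediate
17 | (5R,8S)-2-[2-(3-benzyloxy-4-methoxyphenyl)ethyl]-5-(tert-butoxycarbonyloxy)-8-(tert-butyldimethylsilyloxy)-5,8-dihydro-4H-chromen-4-one | COc1ccc(CCc2cc(=O)c3c(o2)[C@@H](O[Si](C)(C)C(C)(C)C)C=C[C@H]3OC(=O)OC(C)(C)C)cc1OCc1ccccc1 | intermediate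
18 | (5S,6R,7R,8S)-2-[2-(3-benzyloxy-4-methoxyphenyl)ethyl]-5-(tert-butoxycarbonyloxy)-8-(tert-butyldimethylsilyloxy)-6,7-epoxy-5,6,7,8-tetrahydro-4H-chromen-4-one | COc1ccc(CCc2cc(=O)c3c(o2)[C@@H](O[Si](C)(C)C(C)(C)C)[C@@H]4O[C@@H]4[C@H]3OC(=O)OC(C)(C)C)cc1OCc1ccccc1 | intermediate
19 | (5S,6R,7R,8S)-2-[2-(3-benzyloxy-4-methoxyphenyl)ethyl]-8-(tert-butyldimethylsilyloxy)-7-hydroxy-5,6,7,8-tetrahydro-4H-chromen-4-one 5,6-cyclic carbonate | COc1ccc(CCc2cc(=O)c3c(o2)[C@@H](O[Si](C)(C)C(C)(C)C)[C@H](O)[C@H]4OC(=O)O[C@H]43)cc1OCc1ccccc1 | intermediate
20 | (5S,6R,7S,8S)-2-[2-(3-benzyloxy-4-methoxyphenyl)ethyl]-7,8-dihydroxy-5,6,7,8-tetrahydro-4H-chromen-4-one 5,6-cyclic carbonate | COc1ccc(CCc2cc(=O)c3c(o2)[C@@H](O)[C@H](O)[C@H]4OC(=O)O[C@H]43)cc1OCc1ccccc1 | intermediate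
21 | (5S,6S,7R,8S)-2-[2-(3-benzyloxy-4-methoxyphenyl)ethyl]-5,6,7,8-tetrahydroxy-5,6,7,8-tetrahydro-4H-chromen-4-one | COc1ccc(CCc2cc(=O)c3c(o2)[C@@H](O)[C@H](O)[C@@H](O)[C@H]3O)cc1OCc1ccccc1 | intermediate
22 | (5S,6S,7R,8S)-5,6,7,8-tetrahydroxy-2-[2-(3-hydroxy-4-methoxyphenyl)ethyl]-5,6,7,8-tetrahydro-4H-chromen-4-one | COc1ccc(CCc2cc(=O)c3c(o2)[C@@H](O)[C@H](O)[C@@H](O)[C@H]3O)cc1O | target

## Step count and least certain steps

Total: 14 steps. Longest linear sequence: 12 steps (from 7 through steps 3 to 14, or from 1 through steps 1, 2 and 5 to 14).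

**Step 6 (key step).** The most likely failure is a sluggish cycloaddition. The diene is substituted at both termini and only weakly donating, and one terminus must bond to a fully substituted, only moderately activated carbon. Forcing it risks erosion of facial or endo selectivity, misdirected sulfoxide elimination, or loss of acetic acid with aromatisation. The fallback changes the diene from an enol ester to a far more electron-rich silyl dienol ether, so the reaction can run near room temperature at ordinary pressure and the acetate stage is bypassed. It sets out from 12 and 11. Treating 12 with CH3Li (4 equiv) in 1,2-dimethoxyethane at 0 °C and trapping the dienediolate with Me3SiCl should give, with retention of both enolate geometries, (1E,3E)-1,4-bis(trimethylsilyloxy)buta-1,3-diene F1. Cycloaddition of 11 with F1 in toluene at 25–40 °C should proceed under the same facial and endo control through the trimethylsilyl analogue of 13, the endo cycloadduct F2, which should lose p-toluenesulfenic acid to give the (5R,8S)-5,8-bis(trimethylsilyl) ether of 15, F3. Methanol with a trace of citric acid at 0 °C should then release the diol, and the route is rejoined at 15.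

**Step 5.** Possible failures are O- instead of C-acylation of the enolate, attack of the acyl chloride on the sulfinyl oxygen (with Pummerer-type damage or loss of configuration at sulfur), or incomplete ring closure. The fallback introduces sulfur last. It sets out from 6. The lithium enolate of commercial (E)-4-methoxybut-3-en-2-one is acylated with 6 to the methoxy enedione (E)-1-(3-benzyloxy-4-methoxyphenyl)-7-methoxyhept-6-ene-3,5-dione F4, which is cyclised without isolation by CF3CO2H to 2-[2-(3-benzyloxy-4-methoxyphenyl)ethyl]-4H-pyran-4-one F5. Iodine in pyridine should iodinate the α-carbon next to the unsubstituted β-position (conjugate addition of pyridine at the C–H terminus, iodination, elimination) to give 2-[2-(3-benzyloxy-4-methoxyphenyl)ethyl]-5-iodo-4H-pyran-4-one F6. Iodine–magnesium exchange with i-PrMgCl·LiCl at −40 °C and an Andersen-type quench with (1S,2R,5S)-menthyl (R)-p-toluenesulfinate, which proceeds with inversion at sulfur, should deliver the sulfoxide, and the route is rejoined at 11.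

**Step 7.** The likely failure is base-induced deprotonation at C8 followed by 1,4-loss of the C5 acetate and aromatisation, or conjugate addition of methoxide to the pyranone. The fallback replaces base-mediated transesterification by enzymatic hydrolysis at neutral pH. It sets out from 14. A lipase (Candida antarctica lipase B) or pig liver esterase in pH 7 phosphate buffer with acetone as cosolvent should first hydrolyse the exposed C8 ester to give (5R,8S)-5-acetoxy-2-[2-(3-benzyloxy-4-methoxyphenyl)ethyl]-8-hydroxy-5,8-dihydro-4H-chromen-4-one F7 and then, more slowly, the C5 ester, so the route is rejoined at 15.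

**Step 8.** The likely failure is insufficient discrimination between the two hydroxyls, giving the O5 silyl ether and the bis-silyl ether alongside 16. The fallback uses enzymatic recognition instead of a bulky reagent and an ester in place of the silyl ether. It sets out from 15. Lipase-catalysed acylation with vinyl acetate should acetylate the unhindered O8 to give the (5R,8S)-8-acetoxy-5-hydroxy compound F8. The dicarbonate and DMAP then give the (5R,8S)-8-acetoxy-5-(tert-butoxycarbonyloxy) compound F9. mCPBA gives the 6,7-epoxide F10, with the epoxide oxygen trans to O5 and O8. BF3·OEt2 gives the 8-acetoxy-7-hydroxy 5,6-cyclic carbonate F11; the carbonate should outrun the less nucleophilic acetate as the neighbouring group. Catalytic K2CO3 in methanol removes the acetate and the carbonate together, so the route is rejoined at 21 and step 12 is not needed.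

## Further compounds

F1 | step 6 | (1E,3E)-1,4-bis(trimethylsilyloxy)buta-1,3-diene | C[Si](C)(C)O/C=C/C=C/O[Si](C)(C)C
F2 | step 6 | endo cycloadduct of 11 and F1 (trimethylsilyl analogue of 13) | COc1ccc(CCC2=CC(=O)[C@]3([S@](=O)c4ccc(C)cc4)[C@H](O[Si](C)(C)C)C=C[C@H](O[Si](C)(C)C)[C@@H]3O2)cc1OCc1ccccc1
F3 | step 6 | (5R,8S)-2-[2-(3-benzyloxy-4-methoxyphenyl)ethyl]-5,8-bis(trimethylsilyloxy)-5,8-dihydro-4H-chromen-4-one | COc1ccc(CCc2cc(=O)c3c(o2)[C@@H](O[Si](C)(C)C)C=C[C@H]3O[Si](C)(C)C)cc1OCc1ccccc1
F4 | step 5 | (E)-1-(3-benzyloxy-4-methoxyphenyl)-7-methoxyhept-6-ene-3,5-dione | COc1ccc(CCC(=O)CC(=O)/C=C/OC)cc1OCc1ccccc1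
F5 | step 5 | 2-[2-(3-benzyloxy-4-methoxyphenyl)ethyl]-4H-pyran-4-one | COc1ccc(CCc2cc(=O)cco2)cc1OCc1ccccc1
F6 | step 5 | 2-[2-(3-benzyloxy-4-methoxyphenyl)ethyl]-5-iodo-4H-pyran-4-one | COc1ccc(CCc2cc(=O)c(I)co2)cc1OCc1ccccc1
F7 | step 7 | (5R,8S)-5-acetoxy-2-[2-(3-benzyloxy-4-methoxyphenyl)ethyl]-8-hydroxy-5,8-dihydro-4H-chromen-4-one | COc1ccc(CCc2cc(=O)c3c(o2)[C@@H](O)C=C[C@H]3OC(C)=O)cc1OCc1ccccc1
F8 | step 8 | (5R,8S)-8-acetoxy-2-[2-(3-benzyloxy-4-methoxyphenyl)ethyl]-5-hydroxy-5,8-dihydro-4H-chromen-4-one | COc1ccc(CCc2cc(=O)c3c(o2)[C@@H](OC(C)=O)C=C[C@H]3O)cc1OCc1ccccc1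
F9 | step 8 | (5R,8S)-8-acetoxy-2-[2-(3-benzyloxy-4-methoxyphenyl)ethyl]-5-(tert-butoxycarbonyloxy)-5,8-dihydro-4H-chromen-4-one | COc1ccc(CCc2cc(=O)c3c(o2)[C@@H](OC(C)=O)C=C[C@H]3OC(=O)OC(C)(C)C)cc1OCc1ccccc1
F10 | step 8 | 8-acetoxy-5-(tert-butoxycarbonyloxy)-6,7-epoxy analogue of 18 (epoxide oxygen trans to O5 and O8) | COc1ccc(CCc2cc(=O)c3c(o2)[C@@H](OC(C)=O)[C@@H]4O[C@@H]4[C@H]3OC(=O)OC(C)(C)C)cc1OCc1ccccc1
F11 | step 8 | 8-acetoxy-7-hydroxy 5,6-cyclic carbonate (acetyl analogue of 19) | COc1ccc(CCc2cc(=O)c3c(o2)[C@@H](OC(C)=O)[C@H](O)[C@H]4OC(=O)O[C@H]43)cc1OCc1ccccc1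
A1 | alternative 1 | D-glucose (α-pyranose form) | OC[C@H]1O[C@H](O)[C@H](O)[C@@H](O)[C@@H]1O
A2 | alternative 1 | methyl 2,3,4-tri-O-benzyl-6-deoxy-α-D-xylo-hex-5-enopyranoside | CO[C@H]1OC(=C)[C@@H](OCc2ccccc2)[C@H](OCc2ccccc2)[C@H]1OCc1ccccc1
A3 | alternative 1 | (2S,3R,4S,5S)-2,3,4-tris(benzyloxy)-5-hydroxycyclohexan-1-one | O=C1[C@@H](OCc2ccccc2)[C@H](OCc2ccccc2)[C@@H](OCc2ccccc2)[C@@H](O)C1
A4 | alternative 2 | 2-[2-(3-benzyloxy-4-methoxyphenyl)ethyl]-6-(benzyloxymethyl)-5-[(1S,2S)-1,2-bis(benzyloxy)-3-oxopropyl]-4H-pyran-4-one | COc1ccc(CCc2cc(=O)c([C@H](OCc3ccccc3)[C@H](OCc3ccccc3)C=O)c(COCc3ccccc3)o2)cc1OCc1ccccc1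
A5 | alternative 2 | 5,6,8-tri-O-benzyl-7-hydroxy tetrahydrochromone with the phenol benzylated (configuration at C5 to C8 as in 22) | COc1ccc(CCc2cc(=O)c3c(o2)[C@@H](OCc4ccccc4)[C@H](O)[C@@H](OCc4ccccc4)[C@H]3OCc4ccccc4)cc1OCc1ccccc1
A6 | alternative 3 | 2-[2-(3-hydroxy-4-methoxyphenyl)ethyl]-4H-chromen-4-one | COc1ccc(CCc2cc(=O)c3ccccc3o2)cc1O
A7 | alternative 3 | (5S,6R)-5,6-dihydroxy-2-[2-(3-hydroxy-4-methoxyphenyl)ethyl]-5,6-dihydro-4H-chromen-4-one | COc1ccc(CCc2cc(=O)c3c(o2)C=C[C@@H](O)[C@H]3O)cc1O
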